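**Retrosynthetic overview**

1. Target 11 comes from its tetrabenzyl ether 10 by one global hydrogenolysis; the three methyl ethers are carried through from the starting materials.
2. 10 comes from the 1,3-diketone 9 by forming O1–C8a. The feature used is the tetra-oxygenated A ring, whose only unsubstituted carbon (C8a) sits ortho to C4a, the carbon bearing the C4 acyl group; the enol oxygen on C2 is joined to it by anodic dehydrogenation.
3. 9 is cut at C2–C3 (Claisen condensation) into acetophenone 6 (A ring, C3, C4) and benzoate 8 (B ring, C2).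
4. 6 comes from acetosyringone 1 by O-benzylation, ring bromination at the carbon that becomes C5, copper-catalysed hydroxylation and a second benzylation; 8 comes from methyl 3-O-methylgallate 7 by double benzylation.
5. Ring order: the A and B rings are bought as arenes; the pyranone C ring is the only ring formed, in step 7.

Key step: step 7

Remark: the target has no stereocentre and no stereogenic axis, so it is a single achiral compound and no step needs stereocontrol.

**Route**

Step 1
Reactants: 1 acetosyringone, 1-(4-hydroxy-3,5-dimethoxyphenyl)ethanone; 2 benzyl bromide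
Product: 3 1-[4-(benzyloxy)-3,5-dimethoxyphenyl]ethanone
Conditions: BnBr (1.2 equiv), K2CO3, DMF, 60 °C
Reagents that add atoms: benzyl bromide (2), BrCc1ccccc1
Why: Williamson ether synthesis; the phenol para to the acetyl group is acidic enough for K2CO3, and its phenoxide should displace bromide cleanly despite the two flanking methoxy groups.

Step 2
Reactants: 3 1-[4-(benzyloxy)-3,5-dimethoxyphenyl]ethanone
Product: 4 1-[4-(benzyloxy)-2-bromo-3,5-dimethoxyphenyl]ethanone
Conditions: NBS (1.05 equiv), MeCN, 0 °C to rt, dark
Reagents that add atoms: N-bromosuccinimide, O=C1CCC(=O)N1Br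
Why: Electrophilic aromatic bromination; the two equivalent ring C–H positions are each ortho to one methoxy and para to the other, so one ring monobromide is expected, and the polar non-acidic medium should disfavour enol-mediated bromination of the acetyl methyl group.

Step 3
Reactants: 4 1-[4-(benzyloxy)-2-bromo-3,5-dimethoxyphenyl]ethanone
Product: 5 1-[4-(benzyloxy)-2-hydroxy-3,5-dimethoxyphenyl]ethanone
Conditions: Cu(acac)2 (cat.), N,N'-bis(4-hydroxy-2,6-dimethylphenyl)oxalamide (cat.), LiOH·H2O (2.5 equiv), DMSO/H2O 4:1, 80 °C; then aq. HCl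
Reagents that add atoms: lithium hydroxide, [Li+].[OH-]
Why: Copper-catalysed Ullmann-type hydroxylation of an aryl bromide with hydroxide, which the ortho acetyl group should assist by chelating copper, while the benzyl and methyl ethers are inert to the mild base.

Step 4
Reactants: 5 1-[4-(benzyloxy)-2-hydroxy-3,5-dimethoxyphenyl]ethanone; 2 benzyl bromide
Product: 6 1-[2,4-bis(benzyloxy)-3,5-dimethoxyphenyl]ethanone
Conditions: BnBr (1.3 equiv), K2CO3, TBAI (cat.), DMF, 80 °C
Reagents that add atoms: benzyl bromide (2), BrCc1ccccc1
Why: Williamson ether synthesis; the raised temperature in DMF should overcome the hydrogen bond of the 2-hydroxyl to the acetyl carbonyl and give the fully protected A-ring ketone.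

Step 5
Reactants: 7 methyl 3,4-dihydroxy-5-methoxybenzoate; 2 benzyl bromide
Product: 8 methyl 3,4-bis(benzyloxy)-5-methoxybenzoate
Conditions: BnBr (2.4 equiv), K2CO3, DMF, 60 °C
Reagents that add atoms: benzyl bromide (2), BrCc1ccccc1
Why: Double Williamson ether synthesis of the catechol; the methyl ester should survive anhydrous K2CO3.

Step 6
Reactants: 6 1-[2,4-bis(benzyloxy)-3,5-dimethoxyphenyl]ethanone; 8 methyl 3,4-bis(benzyloxy)-5-methoxybenzoate
Product: 9 1-[2,4-bis(benzyloxy)-3,5-dimethoxyphenyl]-3-[3,4-bis(benzyloxy)-5-methoxyphenyl]propane-1,3-dione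
Conditions: NaH (3 equiv), 8 (1.3 equiv), THF, reflux, slow addition of 6; then aq. HCl
Reagents that add atoms: none
Why: Crossed Claisen condensation; the methyl-ketone enolate of 6 (its only enolisable site) should acylate the non-enolisable ester 8, and deprotonation of the product diketone by the excess base drives the equilibrium.

Step 7
Reactants: 9 1-[2,4-bis(benzyloxy)-3,5-dimethoxyphenyl]-3-[3,4-bis(benzyloxy)-5-methoxyphenyl]propane-1,3-dione
Product: 10 5,7-bis(benzyloxy)-2-[3,4-bis(benzyloxy)-5-methoxyphenyl]-6,8-dimethoxy-4H-chromen-4-one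
Conditions: undivided cell, graphite anode, Pt cathode, controlled potential at the first (A-ring) anodic wave found by CV, nBu4NPF6, HFIP/CH2Cl2 1:3, dilute, rt, stopped near 2 F/mol
Reagents that add atoms: none
Why: Proposed new method: one-electron anodic oxidation of the tetra-alkoxy A ring of 9 (the most easily oxidised π-system, its radical cation stabilised by HFIP) should be followed by attack of the C2 enol oxygen of the hydrogen-bonded keto-enol on the A-ring C–H carbon ortho to the acyl group, and a second electron transfer with proton loss should rearomatise the ring as chromone 10 while protons are reduced to H2 at the cathode. The closest known reaction types are anodic dehydrogenative C–O cyclisations of electron-rich arenes with tethered oxygen nucleophiles (biaryl acids to benzocoumarins, anilides to benzoxazoles), oxidative closure of α-aryl ketone enols to benzofurans, and the Cu-catalysed O-arylation of 1-(2-haloaryl)-1,3-diketones, which makes the same ring from a C–Br bond. The pyranone ring closes 6-endo-trig with respect to the C8a–C4a arene bond (O1 to C8a), and no stereocentre is formed. Ring selectivity (A over B) should follow from the lower potential of the ring with four alkoxy groups against three, held by controlled-potential electrolysis; site selectivity follows because C8a is the only C–H on that ring and lies ortho and para to methoxy groups where the radical cation carries most charge, whereas ipso attack at the benzyloxy-bearing ortho carbon is reversible and has no proton to lose. C–O rather than C3-centred coupling should be favoured by working without base, so that the diketone is not oxidised as its enolate, and by high dilution.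

Step 8
Reactants: 10 5,7-bis(benzyloxy)-2-[3,4-bis(benzyloxy)-5-methoxyphenyl]-6,8-dimethoxy-4H-chromen-4-one
Product: 11 5,7,3',4'-tetrahydroxy-6,8,5'-trimethoxyflavone, 2-(3,4-dihydroxy-5-methoxyphenyl)-5,7-dihydroxy-6,8-dimethoxy-4H-chromen-4-one
Conditions: H2 (1 atm), 10% Pd/C, THF/MeOH, rt
Reagents that add atoms: none
Why: Catalytic hydrogenolysis of the four benzyl aryl ethers over Pd/C should leave the methyl ethers and the chromone C2=C3 bond (part of a vinylogous ester, not reduced at one atmosphere) untouched.

**Compound list**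

1 | acetosyringone, 1-(4-hydroxy-3,5-dimethoxyphenyl)ethanone | CC(=O)c1cc(OC)c(O)c(OC)c1 | starting material
2 | benzyl bromide | BrCc1ccccc1 | starting material
3 | 1-[4-(benzyloxy)-3,5-dimethoxyphenyl]ethanone | CC(=O)c1cc(OC)c(OCc2ccccc2)c(OC)c1 | intermediate
4 | 1-[4-(benzyloxy)-2-bromo-3,5-dimethoxyphenyl]ethanone | CC(=O)c1cc(OC)c(OCc2ccccc2)c(OC)c1Br | intermediate
5 | 1-[4-(benzyloxy)-2-hydroxy-3,5-dimethoxyphenyl]ethanone | CC(=O)c1cc(OC)c(OCc2ccccc2)c(OC)c1O | intermediate
6 | 1-[2,4-bis(benzyloxy)-3,5-dimethoxyphenyl]ethanone | CC(=O)c1cc(OC)c(OCc2ccccc2)c(OC)c1OCc1ccccc1 | intermediate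
7 | methyl 3,4-dihydroxy-5-methoxybenzoate | COC(=O)c1cc(O)c(O)c(OC)c1 | starting material
8 | methyl 3,4-bis(benzyloxy)-5-methoxybenzoate | COC(=O)c1cc(OC)c(OCc2ccccc2)c(OCc2ccccc2)c1 | intermediate
9 | 1-[2,4-bis(benzyloxy)-3,5-dimethoxyphenyl]-3-[3,4-bis(benzyloxy)-5-methoxyphenyl]propane-1,3-dione | COc1cc(C(=O)CC(=O)c2cc(OC)c(OCc3ccccc3)c(OC)c2OCc2ccccc2)cc(OCc2ccccc2)c1OCc1ccccc1 | intermediate
10 | 5,7-bis(benzyloxy)-2-[3,4-bis(benzyloxy)-5-methoxyphenyl]-6,8-dimethoxy-4H-chromen-4-one | COc1cc(-c2cc(=O)c3c(OCc4ccccc4)c(OC)c(OCc4ccccc4)c(OC)c3o2)cc(OCc2ccccc2)c1OCc1ccccc1 | intermediate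
11 | 5,7,3',4'-tetrahydroxy-6,8,5'-trimethoxyflavone | COc1cc(-c2cc(=O)c3c(O)c(OC)c(O)c(OC)c3o2)cc(O)c1O | target

**Step count and risks**

Total step count: 8. Longest linear sequence: 7 steps (1, 2, 3, 4, 6, 7, 8) from acetosyringone; step 5 is the one-step branch to the B-ring ester.

Steps most likely to fail:

1. Step 7 (proposed new method). Oxidation may start at the B ring or at the diketone enol and lead to C3-centred dimerisation. The A-ring radical cation may also lose a benzyl group and pass on to quinones, or the product may be oxidised further. Fallback by known chemistry, from 6 to 10: ring bromination of 6 at its last aromatic C–H (NBS, MeCN) should give 1-[2,4-bis(benzyloxy)-6-bromo-3,5-dimethoxyphenyl]ethanone F1. Claisen condensation of F1 with 8 (NaH, THF, reflux) should give 1-[2,4-bis(benzyloxy)-6-bromo-3,5-dimethoxyphenyl]-3-[3,4-bis(benzyloxy)-5-methoxyphenyl]propane-1,3-dione F2. Copper-catalysed intramolecular O-arylation of the enolate (CuI, 1,10-phenanthroline, K2CO3, DMF, 100 °C) should then close the pyranone ring and rejoin the route at 10.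

2. Step 3. Oxidative addition at the C–Br bond flanked by acetyl and methoxy may be slow, so that base-mediated aldol self-condensation of the methyl ketone or hydrodebromination takes over. Fallback, from 4 to 5: Miyaura borylation (B2pin2, Pd(OAc)2/SPhos, KOAc, dioxane, 90 °C) should give 1-[4-(benzyloxy)-3,5-dimethoxy-2-(4,4,5,5-tetramethyl-1,3,2-dioxaborolan-2-yl)phenyl]ethanone F3. Brief oxidation of the C–B bond (NaBO3·4H2O, THF/H2O, rt) should give phenol 5.

3. Step 2. Bromination may occur at the acetyl methyl group through the enol instead of on the ring. Fallback, from 3 to 4: the ketone is masked first (ethylene glycol, TsOH cat., toluene, Dean–Stark) as 2-[4-(benzyloxy)-3,5-dimethoxyphenyl]-2-methyl-1,3-dioxolane F4. With no enolisable carbonyl and a more electron-rich ring, NBS (MeCN, NaHCO3) should give 2-[4-(benzyloxy)-2-bromo-3,5-dimethoxyphenyl]-2-methyl-1,3-dioxolane F5. Hydrolysis (aq. HCl, acetone, rt) should return ketone 4.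

**Further compounds**

F1 | step 7 | 1-[2,4-bis(benzyloxy)-6-bromo-3,5-dimethoxyphenyl]ethanone | CC(=O)c1c(Br)c(OC)c(OCc2ccccc2)c(OC)c1OCc1ccccc1
F2 | step 7 | 1-[2,4-bis(benzyloxy)-6-bromo-3,5-dimethoxyphenyl]-3-[3,4-bis(benzyloxy)-5-methoxyphenyl]propane-1,3-dione | COc1cc(C(=O)CC(=O)c2c(Br)c(OC)c(OCc3ccccc3)c(OC)c2OCc2ccccc2)cc(OCc2ccccc2)c1OCc1ccccc1
F3 | step 3 | 1-[4-(benzyloxy)-3,5-dimethoxy-2-(4,4,5,5-tetramethyl-1,3,2-dioxaborolan-2-yl)phenyl]ethanone | CC(=O)c1cc(OC)c(OCc2ccccc2)c(OC)c1B1OC(C)(C)C(C)(C)O1
F4 | step 2 | 2-[4-(benzyloxy)-3,5-dimethoxyphenyl]-2-methyl-1,3-dioxolane | CC1(OCCO1)c1cc(OC)c(OCc2ccccc2)c(OC)c1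
F5 | step 2 | 2-[4-(benzyloxy)-2-bromo-3,5-dimethoxyphenyl]-2-methyl-1,3-dioxolane | CC1(OCCO1)c1cc(OC)c(OCc2ccccc2)c(OC)c1Br
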